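**Retrosynthetic overview**

- The four benzyl ethers of 17 come off last. The ArCH2–CH2Ar bridge is cut at the bond between C1 of ring B and its CH2: B-alkyl Suzuki coupling of aryl triflate 12 with the 9-BBN adduct of ring A styrene 15.
- Triflate 12 comes from resorcinol 10 (oxygen at C5 benzylated, flanked oxygen at C1 triflated), and 10 from cyclohexane-1,3-dione 9 by dehydrogenation.
- The feature the route rests on is in ring B (central phenol: C1 bridge, C2 and C6 identical 4-hydroxybenzyl groups, C5 OH, C3 and C4 CH). The unit C2–C1–C6 is the α-carbon, carbonyl and α′-carbon of symmetric ketone 6, and C3–C4–C5 is methyl acrylate.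
- Ring B is the only ring built: Michael addition forms C2–C3 and Claisen closure forms C6–C5. Ring A and the two pendant phenol rings are bought.
- Ketone 6 comes from dimethyl acetonedicarboxylate by two separate benzylations with 4-(benzyloxy)benzyl chloride, one at each flanking carbon, then hydrolysis and decarboxylation. Styrene 15 comes from 3-hydroxy-5-methoxybenzaldehyde.

Key step: step 4

Remark: the target has no stereocentre. The stereocentres of 3, 4 and 5 are carried as mixtures and vanish on decarboxylation in step 3; those of 8 and 9 vanish on aromatization in step 5. 3-Hydroxy-5-methoxybenzaldehyde (13) is taken as a purchasable compound.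

**Route**

Step 1
Reactants: 1 dimethyl 1,3-acetonedicarboxylate; 2 4-(benzyloxy)benzyl chloride
Product: 3 dimethyl 2-[4-(benzyloxy)benzyl]-3-oxopentanedioate (racemic)
Conditions: 1 (1.5 equiv.), NaH (1.0 equiv.), THF, 0 °C; 2 (1.0 equiv.), NaI (cat.), 0 °C → rt
Reagents that add atoms: none
Why: SN2 C-alkylation of the sodium enolate of the β-keto diester by the benzylic chloride, in which the excess of 1 and a single equivalent of base should hold the reaction at the monoalkylated stage, with unreacted 1 removed on purification.

Step 2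
Reactants: 3 dimethyl 2-[4-(benzyloxy)benzyl]-3-oxopentanedioate; 2 4-(benzyloxy)benzyl chloride
Product: 4 dimethyl 2,4-bis[4-(benzyloxy)benzyl]-3-oxopentanedioate (mixture of diastereomers)
Conditions: NaH (1.05 equiv.), THF/DMF, 0 °C; 2 (1.05 equiv.), NaI (cat.), 50 °C
Reagents that add atoms: none
Why: Second enolate C-alkylation, in which deprotonation and attack should take place at the still unsubstituted, more acidic and less hindered CH2 of 3, so that one benzyl group ends up on each carbon flanking the ketone.

Step 3
Reactants: 4 dimethyl 2,4-bis[4-(benzyloxy)benzyl]-3-oxopentanedioate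
Product: 6 1,5-bis[4-(benzyloxy)phenyl]pentan-3-one, via keto diacid 5 (not isolated)
Conditions: NaOH (1 M aq.), MeOH/THF, rt; then HCl (aq.) to pH 1, 50 °C
Reagents that add atoms: none
Why: Ester saponification followed by decarboxylation of the β-keto diacid (ketonic cleavage of the acetoacetic ester type) should give the symmetric ketone, with both stereocentres removed and the benzyl ethers untouched by dilute base and dilute acid.

Step 4
Reactants: 6 1,5-bis[4-(benzyloxy)phenyl]pentan-3-one; 7 methyl acrylate
Product: 9 2,4-bis[4-(benzyloxy)benzyl]cyclohexane-1,3-dione (mixture of diastereomers and enol tautomers), via Michael adduct keto ester 8 (not isolated)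
Conditions: KOtBu (2.2 equiv.), THF, −10 °C; 7 (1.0 equiv.) added slowly; → rt; aq. HCl
Reagents that add atoms: none
Why: KOtBu generates the potassium enolate of 6, which adds to the β-carbon of 7 (C2–C3 bond); proton transfer in adduct 8 gives the α′ enolate, which attacks the ester carbonyl and expels methoxide (C6–C5 bond), and the 1,3-dione is at once deprotonated to its stabilized enolate, which makes the sequence irreversible. The closest known reaction type is the consecutive Michael–Claisen synthesis of cyclohexane-1,3-diones from enolizable ketones and acrylates under alkoxide or hydride bases. Ring B closes in a 6-(enolexo)-exo-trig Claisen (Dieckmann-type) condensation; attack by the other enolizable carbon of 8 would give a four-membered ring and does not compete. The two new stereocentres (the benzyl-bearing ring carbons) are not controlled and need not be, since both are epimerizable and are erased by the aromatization in step 5. The selectivity needed is one Michael addition followed by closure, not a second Michael addition or acrylate oligomerization; the symmetry of 6 removes any question of regiochemistry, and slow addition of one equivalent of 7 to excess base at low temperature, with fast closure to the unreactive dione enolate, should keep the concentration of free acrylate low.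

Step 5
Reactants: 9 2,4-bis[4-(benzyloxy)benzyl]cyclohexane-1,3-dione
Product: 10 2,4-bis[4-(benzyloxy)benzyl]benzene-1,3-diol
Conditions: Hg(OAc)2 (2.2 equiv.), NaOAc, AcOH, reflux; aq. HCl work-up
Reagents that add atoms: none
Why: Dehydrogenation of a cyclohexane-1,3-dione with Hg(OAc)2 (mercuration of the dione enol, then loss of reduced mercury together with a neighbouring hydrogen) should introduce the one further ring double bond, and the resulting cyclohexenedione tautomerizes to the resorcinol; no hydrogen gas is released, so the benzyl ethers, which would be at risk over Pd/C at high temperature, should survive buffered acetic acid.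

Step 6
Reactants: 10 2,4-bis[4-(benzyloxy)benzyl]benzene-1,3-diol
Product: 11 3-(benzyloxy)-2,6-bis[4-(benzyloxy)benzyl]phenol
Conditions: BnBr (1.0 equiv.), K2CO3 (1.0 equiv.), acetone, rt
Reagents that add atoms: benzyl bromide, BrCc1ccccc1
Why: Williamson etherification with one equivalent of halide and a weak base, in which the hydroxyl that becomes the C5 oxygen of ring B (one ortho benzyl, one ortho H) is less shielded and slightly more acidic than the hydroxyl flanked by two benzyl groups, so that its mono-ether should predominate; the regioisomer and the bis-ether are removed by chromatography.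

Step 7
Reactants: 11 3-(benzyloxy)-2,6-bis[4-(benzyloxy)benzyl]phenol
Product: 12 3-(benzyloxy)-2,6-bis[4-(benzyloxy)benzyl]phenyl trifluoromethanesulfonate
Conditions: Tf2O, pyridine, CH2Cl2, 0 °C → rt
Reagents that add atoms: trifluoromethanesulfonic anhydride, O=S(=O)(OS(=O)(=O)C(F)(F)F)C(F)(F)F
Why: O-sulfonylation of a phenol with the small, highly electrophilic anhydride, which is known to proceed on 2,6-dialkylphenols, turns the flanked C1 oxygen into a leaving group for cross-coupling.

Step 8
Reactants: 13 3-hydroxy-5-methoxybenzaldehyde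
Product: 14 3-(benzyloxy)-5-methoxybenzaldehyde
Conditions: BnBr, K2CO3, DMF, rt
Reagents that add atoms: benzyl bromide, BrCc1ccccc1
Why: Williamson etherification of the only phenol, which protects the ring A hydroxyl with the same group that is removed at the end.

Step 9
Reactants: 14 3-(benzyloxy)-5-methoxybenzaldehyde
Product: 15 1-(benzyloxy)-3-ethenyl-5-methoxybenzene
Conditions: Ph3PCH3Br, KOtBu, THF, 0 °C → rt
Reagents that add atoms: methyltriphenylphosphonium bromide, C[P+](c1ccccc1)(c1ccccc1)c1ccccc1.[Br-]
Why: Wittig methylenation of an aromatic aldehyde with the unstabilized ylide should give the styrene directly.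

Step 10
Reactants: 15 1-(benzyloxy)-3-ethenyl-5-methoxybenzene; 12 3-(benzyloxy)-2,6-bis[4-(benzyloxy)benzyl]phenyl trifluoromethanesulfonate
Product: 17 1-(benzyloxy)-3-{2-[3-(benzyloxy)-5-methoxyphenyl]ethyl}-2,4-bis[4-(benzyloxy)benzyl]benzene, via B-alkyl-9-BBN borane 16 (not isolated)
Conditions: 15 (1.5 equiv.), 9-BBN dimer, THF, 0 °C → rt; then 12, Pd(OAc)2 (cat.), SPhos (2-dicyclohexylphosphino-2′,6′-dimethoxybiphenyl), K3PO4 (aq.), THF, 65 °C
Reagents that add atoms: none
Why: Anti-Markovnikov hydroboration of the styrene with 9-BBN gives the primary alkylborane, which after activation by base transmetalates to the arylpalladium species formed by oxidative addition of zerovalent palladium to the triflate (the bulky biaryl phosphine serves the di-ortho-substituted centre), and reductive elimination forms the C1–CH2 bond in a B-alkyl Suzuki–Miyaura coupling.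

Step 11
Reactants: 17 1-(benzyloxy)-3-{2-[3-(benzyloxy)-5-methoxyphenyl]ethyl}-2,4-bis[4-(benzyloxy)benzyl]benzene
Product: 18 3-[2-(3-hydroxy-5-methoxyphenyl)ethyl]-2,4-bis(4-hydroxybenzyl)phenol (target)
Conditions: H2 (1 atm), Pd/C (10 wt% palladium on carbon), EtOAc/MeOH, rt
Reagents that add atoms: none
Why: Catalytic hydrogenolysis should cleave all four benzyl aryl ethers at once, while the methyl ether, the diarylmethane CH2 groups and the bibenzyl bridge are inert.

**Compound list**

1 | dimethyl 1,3-acetonedicarboxylate (dimethyl 3-oxopentanedioate) | COC(=O)CC(=O)CC(=O)OC | starting material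
2 | 4-(benzyloxy)benzyl chloride | ClCc1ccc(OCc2ccccc2)cc1 | starting material
3 | dimethyl 2-[4-(benzyloxy)benzyl]-3-oxopentanedioate (racemic) | COC(=O)CC(=O)C(Cc1ccc(OCc2ccccc2)cc1)C(=O)OC | intermediate
4 | dimethyl 2,4-bis[4-(benzyloxy)benzyl]-3-oxopentanedioate (mixture of diastereomers) | COC(=O)C(Cc1ccc(OCc2ccccc2)cc1)C(=O)C(Cc1ccc(OCc2ccccc2)cc1)C(=O)OC | intermediate
5 | 2,4-bis[4-(benzyloxy)benzyl]-3-oxopentanedioic acid (mixture of diastereomers) | OC(=O)C(Cc1ccc(OCc2ccccc2)cc1)C(=O)C(Cc1ccc(OCc2ccccc2)cc1)C(=O)O | intermediate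
6 | 1,5-bis[4-(benzyloxy)phenyl]pentan-3-one | O=C(CCc1ccc(OCc2ccccc2)cc1)CCc1ccc(OCc2ccccc2)cc1 | intermediate
7 | methyl acrylate | C=CC(=O)OC | starting material
8 | methyl 4-[4-(benzyloxy)benzyl]-7-[4-(benzyloxy)phenyl]-5-oxoheptanoate (racemic) | COC(=O)CCC(Cc1ccc(OCc2ccccc2)cc1)C(=O)CCc1ccc(OCc2ccccc2)cc1 | intermediate
9 | 2,4-bis[4-(benzyloxy)benzyl]cyclohexane-1,3-dione (mixture of diastereomers) | O=C1CCC(Cc2ccc(OCc3ccccc3)cc2)C(=O)C1Cc1ccc(OCc2ccccc2)cc1 | intermediate
10 | 2,4-bis[4-(benzyloxy)benzyl]benzene-1,3-diol | Oc1ccc(Cc2ccc(OCc3ccccc3)cc2)c(O)c1Cc1ccc(OCc2ccccc2)cc1 | intermediate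
11 | 3-(benzyloxy)-2,6-bis[4-(benzyloxy)benzyl]phenol | Oc1c(Cc2ccc(OCc3ccccc3)cc2)ccc(OCc2ccccc2)c1Cc1ccc(OCc2ccccc2)cc1 | intermediate
12 | 3-(benzyloxy)-2,6-bis[4-(benzyloxy)benzyl]phenyl trifluoromethanesulfonate | O=S(=O)(Oc1c(Cc2ccc(OCc3ccccc3)cc2)ccc(OCc2ccccc2)c1Cc1ccc(OCc2ccccc2)cc1)C(F)(F)F | intermediate
13 | 3-hydroxy-5-methoxybenzaldehyde | COc1cc(O)cc(C=O)c1 | starting material
14 | 3-(benzyloxy)-5-methoxybenzaldehyde | COc1cc(OCc2ccccc2)cc(C=O)c1 | intermediate
15 | 1-(benzyloxy)-3-ethenyl-5-methoxybenzene | COc1cc(OCc2ccccc2)cc(C=C)c1 | intermediate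
16 | 9-{2-[3-(benzyloxy)-5-methoxyphenyl]ethyl}-9-borabicyclo[3.3.1]nonane | COc1cc(OCc2ccccc2)cc(CCB2C3CCCC2CCC3)c1 | intermediate
17 | 1-(benzyloxy)-3-{2-[3-(benzyloxy)-5-methoxyphenyl]ethyl}-2,4-bis[4-(benzyloxy)benzyl]benzene | COc1cc(OCc2ccccc2)cc(CCc2c(Cc3ccc(OCc4ccccc4)cc3)ccc(OCc3ccccc3)c2Cc2ccc(OCc3ccccc3)cc2)c1 | intermediate
18 | 3-[2-(3-hydroxy-5-methoxyphenyl)ethyl]-2,4-bis(4-hydroxybenzyl)phenol | COc1cc(O)cc(CCc2c(Cc3ccc(O)cc3)ccc(O)c2Cc2ccc(O)cc2)c1 | target

**Step count**

Total steps: 11. Longest linear sequence: 9 (steps 1–7, 10 and 11).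

**Steps most likely to fail**

Step 4. What may go wrong is a second Michael addition to the open-chain adduct before ring closure, anionic oligomerization of the acrylate, or reversal of the Michael addition. The fallback separates the two bond formations. It sets out from 6, which is condensed with pyrrolidine (TsOH cat., toluene, water removal) to the enamine 1-{1,5-bis[4-(benzyloxy)phenyl]pent-2-en-3-yl}pyrrolidine F1. A Stork enamine addition to 7 (MeCN, reflux) and hydrolysis with aqueous acetic acid should stop cleanly at the mono-adduct 8, which is now isolated. Closing 8 with KOtBu in THF in a separate Claisen (Dieckmann-type) condensation brings the sequence back to the route at 9.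

Step 5. What may go wrong is electrophilic mercuration of the electron-rich benzyloxyphenyl rings, incomplete dehydrogenation, or oxidation at the diarylmethane CH2 groups. The fallback sets out from 9 and fixes the dione as a diene before oxidation. Double O-silylation (TMSOTf, Et3N, CH2Cl2, 0 °C) gives 2,4-bis[4-(benzyloxy)benzyl]-1,3-bis(trimethylsilyloxy)cyclohexa-1,3-diene F2 (or its diene regioisomer, which behaves the same way). DDQ (1 equiv., 0 °C) removes hydride and a proton from the ring CH2–CH2 unit, a fast cyclohexadiene-to-arene dehydrogenation, to give 1,3-bis(trimethylsilyloxy)-2,4-bis[4-(benzyloxy)benzyl]benzene F3. K2CO3 in MeOH cleaves the silyl ethers and returns to the route at 10.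

Step 10. What may go wrong is slow oxidative addition and transmetalation at the di-ortho-substituted triflate, with β-hydride elimination of the alkylpalladium intermediate and S–O hydrolysis of the triflate back to 11 as competing processes. The fallback replaces the sp3 boron partner by an sp2 coupling of the same two fragments. It sets out from 12 and 15: a Mizoroki–Heck reaction (Pd(OAc)2, PPh3, LiCl, Et3N, DMF, 100 °C) should give the stilbene 1-(benzyloxy)-3-{(E)-2-[3-(benzyloxy)-5-methoxyphenyl]ethenyl}-2,4-bis[4-(benzyloxy)benzyl]benzene F4. Hydrogenation of F4 over Pd/C (H2, EtOAc/MeOH) saturates the alkene and removes the four benzyl groups in the same operation, returning to the route at 18.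

**Further compounds**

F1 | step 4 | 1-{1,5-bis[4-(benzyloxy)phenyl]pent-2-en-3-yl}pyrrolidine (E/Z mixture) | C(Cc1ccc(OCc2ccccc2)cc1)=C(CCc1ccc(OCc2ccccc2)cc1)N1CCCC1
F2 | step 5 | 2,4-bis[4-(benzyloxy)benzyl]-1,3-bis(trimethylsilyloxy)cyclohexa-1,3-diene | C[Si](C)(C)OC1=C(Cc2ccc(OCc3ccccc3)cc2)C(O[Si](C)(C)C)=C(Cc2ccc(OCc3ccccc3)cc2)CC1
F3 | step 5 | 1,3-bis(trimethylsilyloxy)-2,4-bis[4-(benzyloxy)benzyl]benzene | C[Si](C)(C)Oc1ccc(Cc2ccc(OCc3ccccc3)cc2)c(O[Si](C)(C)C)c1Cc1ccc(OCc2ccccc2)cc1
F4 | step 10 | 1-(benzyloxy)-3-{(E)-2-[3-(benzyloxy)-5-methoxyphenyl]ethenyl}-2,4-bis[4-(benzyloxy)benzyl]benzene | COc1cc(OCc2ccccc2)cc(/C=C/c2c(Cc3ccc(OCc4ccccc4)cc3)ccc(OCc3ccccc3)c2Cc2ccc(OCc3ccccc3)cc2)c1
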